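**Plan**
- Retrosynthesis: the C8–O–C4''' diaryl ether is cut first (Ullmann union of an 8-hydroxyflavone with a 4'-bromoflavone). Then bond C4a–C5 of ring A of the 5-hydroxy-7-methoxyflavone half is cut, then the side-chain C–C bonds back to a 6-aryl-2-methyl-4-pyranone and its triketone.
- Enabling feature: ring A of that half is a phloroglucinol ring (oxygens at C5, C7 and C8a) fused through C4a–C8a to pyranone ring C. This is the pattern of a Claisen-folded polyketide chain, so ring C can be made first as a 4-pyranone and ring A folded onto its C3.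
- Forward, bromide half: pentane-2,4-dione and methyl 4-bromobenzoate give the triketone, then the pyranone (ring C); carboxylation and two-carbon homologation give the β-keto ester; Claisen closure gives ring A; O-methylation follows.
- Forward, phenol half and union: acacetin is 7-O-benzylated and 8-hydroxylated (Elbs). CuI-catalysed etherification joins the halves, and BCl3 removes the benzyl group and the chelated 5-O-methyl group.
- The target has no stereocentre. Only regiochemistry must be controlled: chelation of the 5-OH groups, para-selective Elbs oxidation, and a single reachable carbon in the Claisen step.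

Key step: step 5

Remark: the 1,3-dicarbonyl compounds 3, 8, 9 and 10 are written as single tautomers; each will exist as a keto–enol mixture, which does not affect the chemistry.

**Route**

Step 1
Reactants: 1 pentane-2,4-dione; 2 methyl 4-bromobenzoate
Product: 3 1-(4-bromophenyl)hexane-1,3,5-trione
Conditions: NaH (5 equiv), DME, reflux; then aq. HCl, 0 °C
Reagents that add atoms: none
Why: Terminal Claisen aroylation of a β-diketone: under excess NaH the diketone is acylated at its methyl carbon through the dianion, and deprotonation of the triketone drives the condensation; the aryl bromide is inert to NaH.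

Step 2
Reactants: 3 1-(4-bromophenyl)hexane-1,3,5-trione
Product: 4 2-(4-bromophenyl)-6-methyl-4H-pyran-4-one
Conditions: conc. H2SO4, 0 °C → rt; ice–water
Reagents that add atoms: none
Why: Acid-catalysed cyclodehydration of a 1,3,5-triketone, which in cold concentrated H2SO4 should close to the 4-pyranone.

Step 3
Reactants: 4 2-(4-bromophenyl)-6-methyl-4H-pyran-4-one
Product: 6 2-[6-(4-bromophenyl)-4-oxo-4H-pyran-2-yl]acetic acid, via lithium pyranone dienolate 5 (not isolated)
Conditions: LiN(SiMe3)2 (1.2 equiv), THF, −78 °C; then cannulated into CO2-saturated THF, −78 → 0 °C; cold 1 M HCl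
Reagents that add atoms: carbon dioxide, O=C=O
Why: Lateral (vinylogous) deprotonation of the 2-methyl group of a 4-pyranone and carboxylation of the dienolate at its exocyclic carbon; the bulky amide neither adds to the pyranone nor exchanges the aryl bromide, and inverse addition into excess CO2 limits proton transfer to the product.

Step 4
Reactants: 6 2-[6-(4-bromophenyl)-4-oxo-4H-pyran-2-yl]acetic acid; 7 Meldrum's acid (2,2-dimethyl-1,3-dioxane-4,6-dione)
Product: 9 methyl 4-[6-(4-bromophenyl)-4-oxo-4H-pyran-2-yl]-3-oxobutanoate, via acyl Meldrum's acid 8 (not isolated)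
Conditions: EDC·HCl, DMAP, CH2Cl2, 0 °C → rt; aq. KHSO4 wash; then MeOH, reflux
Reagents that add atoms: methanol, CO
Why: Meldrum's acid β-keto ester synthesis: carbodiimide/DMAP C-acylation of 7, then methanolysis through the acylketene with loss of acetone and CO2; adding the two carbons at the acid stage avoids an enolisable malonyl electrophile, which would only protonate dienolate 5.

Step 5
Reactants: 9 methyl 4-[6-(4-bromophenyl)-4-oxo-4H-pyran-2-yl]-3-oxobutanoate
Product: 11 2-(4-bromophenyl)-5,7-dihydroxy-4H-chromen-4-one, via triketo tautomer 10 (not isolated)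
Conditions: Mg(OMe)2 (4 equiv), MeOH (0.02 M), reflux; then 2 M HCl, AcOH, 60 °C
Reagents that add atoms: none
Why: Mg(OMe)2 removes a proton from the CH2 between pyranone C2 and the ketone, giving an extended enolate delocalised onto pyranone C3 and the C4 oxygen, while divalent magnesium bridges the side-chain carbonyls and holds the ester next to C3; C3 adds to the ester carbonyl, methoxide leaves, the C4a–C5 bond is formed and triketone 10 enolises twice to the aromatic 5,7-diol. The closest known reaction type is the Claisen-mode cyclisation of 3,5,7-triketo esters and of pyrone-masked polyketide chains to acylphloroglucinols under Mg(OMe)2, here applied to a 6-aryl-4-pyranone. Ring A closes in a 6-(enolexo)-exo-trig mode, since attack through the exocyclic carbon would need a four-membered ring. No stereocentre is formed. The step needs Claisen rather than aldol folding and a single site of C-acylation: with ring C intact the only aldol acceptor, the C4 carbonyl, is a vinylogous ester that the chain could reach only through a bridged ring, and C3 is the only nucleophilic carbon within reach of the ester. Should methoxide open ring C reversibly, magnesium chelation still favours the Claisen mode and the warm acid work-up recloses the resulting 2-hydroxyaryl 1,3-diketone to the same flavone 11.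

Step 6
Reactants: 11 2-(4-bromophenyl)-5,7-dihydroxy-4H-chromen-4-one
Product: 12 2-(4-bromophenyl)-5,7-dimethoxy-4H-chromen-4-one
Conditions: Me2SO4 (excess), K2CO3, acetone, reflux
Reagents that add atoms: dimethyl sulfate, COS(=O)(=O)OC
Why: Williamson O-methylation; the 7-OH reacts readily and the hydrogen-bonded 5-OH follows under excess reagent at reflux, so the bromide carries no free chelating phenol into the copper coupling, and the 5-O-methyl group is the one a Lewis acid later removes selectively.

Step 7
Reactants: 13 acacetin (5,7-dihydroxy-2-(4-methoxyphenyl)-4H-chromen-4-one)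
Product: 14 7-(benzyloxy)-5-hydroxy-2-(4-methoxyphenyl)-4H-chromen-4-one
Conditions: BnBr (1.1 equiv), K2CO3, acetone, reflux
Reagents that add atoms: benzyl bromide, BrCc1ccccc1
Why: Williamson etherification selective for the acidic 7-OH, because the 5-OH is hydrogen-bonded to the C4 carbonyl and does not react with one equivalent of benzyl bromide under K2CO3 in acetone.

Step 8
Reactants: 14 7-(benzyloxy)-5-hydroxy-2-(4-methoxyphenyl)-4H-chromen-4-one
Product: 16 7-(benzyloxy)-5,8-dihydroxy-2-(4-methoxyphenyl)-4H-chromen-4-one, via potassium 8-sulfate ester 15 (not isolated)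
Conditions: K2S2O8, aq. KOH, pyridine, 0 °C → rt; acidify, extract unchanged 14; then aq. HCl, Na2SO3 (trace), 85 °C
Reagents that add atoms: potassium peroxodisulfate, [K+].[K+].[O-]S(=O)(=O)OOS(=O)(=O)[O-]
Why: Elbs persulfate oxidation: the 5-phenoxide attacks the peroxide oxygen through its para carbon C8 to give aryl sulfate 15, which hot dilute acid hydrolyses; this is an established way from 7-alkoxy-5-hydroxyflavones to their 5,8-dihydroxy derivatives.

Step 9
Reactants: 12 2-(4-bromophenyl)-5,7-dimethoxy-4H-chromen-4-one; 16 7-(benzyloxy)-5,8-dihydroxy-2-(4-methoxyphenyl)-4H-chromen-4-one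
Product: 17 7-(benzyloxy)-8-[4-(5,7-dimethoxy-4-oxo-4H-chromen-2-yl)phenoxy]-5-hydroxy-2-(4-methoxyphenyl)-4H-chromen-4-one
Conditions: CuI (20 mol%), picolinic acid (40 mol%), K3PO4 (1.5 equiv), degassed DMSO, 90 °C, Ar
Reagents that add atoms: none
Why: Ullmann-type diaryl ether synthesis catalysed by monovalent copper: the non-chelated, more acidic 8-OH gives the copper phenoxide while the 5-OH stays hydrogen-bonded, the aryl bromide is activated by conjugation with the chromone, and picolinic acid is a ligand suited to di-ortho-substituted phenols.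

Step 10
Reactants: 17 7-(benzyloxy)-8-[4-(5,7-dimethoxy-4-oxo-4H-chromen-2-yl)phenoxy]-5-hydroxy-2-(4-methoxyphenyl)-4H-chromen-4-one
Product: 18 8-[4-(5-hydroxy-7-methoxy-4-oxo-4H-chromen-2-yl)phenoxy]-5,7-dihydroxy-2-(4-methoxyphenyl)-4H-chromen-4-one (CNP0124888.0)
Conditions: BCl3 (8 equiv), pentamethylbenzene, CH2Cl2, −78 °C → rt; then MeOH, aq. HCl
Reagents that add atoms: none
Why: Lewis-acid ether cleavage: BCl3 removes the benzyl group (cation trapped by pentamethylbenzene) and, through a six-membered boron chelate with the C4 carbonyl, only the peri 5-methoxy group, while the non-chelated 7- and 4'-methoxy groups and the diaryl ether should be stable at this temperature.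

**Compound list**

1 | pentane-2,4-dione | CC(=O)CC(C)=O | starting material
2 | methyl 4-bromobenzoate | COC(=O)c1ccc(Br)cc1 | starting material
3 | 1-(4-bromophenyl)hexane-1,3,5-trione | CC(=O)CC(=O)CC(=O)c1ccc(Br)cc1 | intermediate
4 | 2-(4-bromophenyl)-6-methyl-4H-pyran-4-one | Cc1cc(=O)cc(-c2ccc(Br)cc2)o1 | intermediate
5 | lithium 6-(4-bromophenyl)-2-methylidene-2H-pyran-4-olate (lateral dienolate of 4) | [Li+].[O-]C1=CC(=C)OC(-c2ccc(Br)cc2)=C1 | intermediate
6 | 2-[6-(4-bromophenyl)-4-oxo-4H-pyran-2-yl]acetic acid | OC(=O)Cc1cc(=O)cc(-c2ccc(Br)cc2)o1 | intermediate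
7 | Meldrum's acid (2,2-dimethyl-1,3-dioxane-4,6-dione) | CC1(C)OC(=O)CC(=O)O1 | starting material
8 | 5-{2-[6-(4-bromophenyl)-4-oxo-4H-pyran-2-yl]-1-hydroxyethylidene}-2,2-dimethyl-1,3-dioxane-4,6-dione | CC1(C)OC(=O)C(=C(O)Cc2cc(=O)cc(-c3ccc(Br)cc3)o2)C(=O)O1 | intermediate
9 | methyl 4-[6-(4-bromophenyl)-4-oxo-4H-pyran-2-yl]-3-oxobutanoate | COC(=O)CC(=O)Cc1cc(=O)cc(-c2ccc(Br)cc2)o1 | intermediate
10 | 2-(4-bromophenyl)-6,8-dihydro-4H-chromene-4,5,7-trione | O=C1CC(=O)c2c(C1)oc(-c1ccc(Br)cc1)cc2=O | intermediate
11 | 2-(4-bromophenyl)-5,7-dihydroxy-4H-chromen-4-one | Oc1cc(O)c2c(=O)cc(-c3ccc(Br)cc3)oc2c1 | intermediate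
12 | 2-(4-bromophenyl)-5,7-dimethoxy-4H-chromen-4-one | COc1cc(OC)c2c(=O)cc(-c3ccc(Br)cc3)oc2c1 | intermediate
13 | acacetin (5,7-dihydroxy-2-(4-methoxyphenyl)-4H-chromen-4-one) | COc1ccc(-c2cc(=O)c3c(O)cc(O)cc3o2)cc1 | starting material
14 | 7-(benzyloxy)-5-hydroxy-2-(4-methoxyphenyl)-4H-chromen-4-one | COc1ccc(-c2cc(=O)c3c(O)cc(OCc4ccccc4)cc3o2)cc1 | intermediate
15 | potassium 7-(benzyloxy)-5-hydroxy-2-(4-methoxyphenyl)-4-oxo-4H-chromen-8-yl sulfate | COc1ccc(-c2cc(=O)c3c(O)cc(OCc4ccccc4)c(OS(=O)(=O)[O-])c3o2)cc1.[K+] | intermediate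
16 | 7-(benzyloxy)-5,8-dihydroxy-2-(4-methoxyphenyl)-4H-chromen-4-one | COc1ccc(-c2cc(=O)c3c(O)cc(OCc4ccccc4)c(O)c3o2)cc1 | intermediate
17 | 7-(benzyloxy)-8-[4-(5,7-dimethoxy-4-oxo-4H-chromen-2-yl)phenoxy]-5-hydroxy-2-(4-methoxyphenyl)-4H-chromen-4-one | COc1ccc(-c2cc(=O)c3c(O)cc(OCc4ccccc4)c(Oc4ccc(-c5cc(=O)c6c(OC)cc(OC)cc6o5)cc4)c3o2)cc1 | intermediate
18 | 8-[4-(5-hydroxy-7-methoxy-4-oxo-4H-chromen-2-yl)phenoxy]-5,7-dihydroxy-2-(4-methoxyphenyl)-4H-chromen-4-one | COc1ccc(-c2cc(=O)c3c(O)cc(O)c(Oc4ccc(-c5cc(=O)c6c(O)cc(OC)cc6o5)cc4)c3o2)cc1 | target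

**Step count**

Total step count: 10. Longest linear sequence: 8 steps (steps 1–6, 9, 10); the acacetin branch (steps 7, 8) joins at step 9.

**Steps most likely to fail**

1. Step 5 (Claisen closure of ring A). The magnesium enolate may fail to close, because the ester sits in a chelated, enolised β-keto ester and is a weak electrophile. Methoxide may also open ring C and divert the chain to aldol folding or to retro-Claisen loss of the aroyl group. A lithium amide in excess would be expected to hold the substrate as an unreactive polyanion, which is why an equilibrating magnesium base is chosen. Fallback: the fallback sets out from 2 and builds ring C last instead of ring A. Claisen condensation of 2 with commercially available 1-(2-hydroxy-4,6-dimethoxyphenyl)ethanone (NaH, THF, reflux) should give 1-(4-bromophenyl)-3-(2-hydroxy-4,6-dimethoxyphenyl)propane-1,3-dione F1. Cyclodehydration of this Baker–Venkataraman-type diketone in AcOH with catalytic H2SO4 at 100 °C should give the flavone, and the route is rejoined at 12.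

2. Step 9 (copper-catalysed etherification). Adventitious oxygen or divalent copper may oxidise the 5,8-dihydroxy ring to the quinone. The 5-hydroxy-4-keto chelate may sequester the catalyst, the 5-oxygen may be arylated in competition, and the di-ortho-substituted 8-phenoxide may couple slowly. Fallback: a metal-free arylation with a diaryliodonium salt, setting out from 12. Halogen exchange (NaI, CuI cat., N,N'-dimethylethylenediamine, dioxane, 110 °C) should give 2-(4-iodophenyl)-5,7-dimethoxy-4H-chromen-4-one F2. Oxidation with mCPBA and TsOH·H2O in MeCN followed by 1,3,5-trimethoxybenzene should give [4-(5,7-dimethoxy-4-oxo-4H-chromen-2-yl)phenyl](2,4,6-trimethoxyphenyl)iodonium 4-methylbenzenesulfonate F3, a salt of trivalent iodine. Treating 16 with F3 and K2CO3 in toluene at 50 °C should transfer the electron-poor flavonyl aryl group to the 8-oxygen, and the route is rejoined at 17.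

3. Step 8 (Elbs oxidation). Persulfate oxidations of this kind tend to stop at partial conversion. The product hydroquinone may be oxidised further, and part of the benzyl ether may be lost during the acidic sulfate hydrolysis. Fallback: the 8-oxygen is introduced through an aryl iodide, setting out from 14.
   - Methylation of the 5-OH (Me2SO4, K2CO3, acetone, prolonged reflux) should give 7-(benzyloxy)-5-methoxy-2-(4-methoxyphenyl)-4H-chromen-4-one F4.
   - Iodination (I2, CF3CO2Ag, CH2Cl2), which in 5,7-dialkoxyflavones is directed to C8, should give 7-(benzyloxy)-8-iodo-5-methoxy-2-(4-methoxyphenyl)-4H-chromen-4-one F5.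
   - Miyaura borylation (B2pin2, PdCl2(dppf), KOAc, dioxane, 90 °C) should give 7-(benzyloxy)-5-methoxy-2-(4-methoxyphenyl)-8-(4,4,5,5-tetramethyl-1,3,2-dioxaborolan-2-yl)-4H-chromen-4-one F6, which is oxidised without isolation (NaBO3·4H2O, THF–water) to 7-(benzyloxy)-8-hydroxy-5-methoxy-2-(4-methoxyphenyl)-4H-chromen-4-one F7.
   - This phenol has neither a hydroquinone nor a free chelating hydroxyl. Coupling with 12 under the conditions of step 9 should give 7-(benzyloxy)-8-[4-(5,7-dimethoxy-4-oxo-4H-chromen-2-yl)phenoxy]-5-methoxy-2-(4-methoxyphenyl)-4H-chromen-4-one F8.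
   - BCl3 under the conditions of step 10 should cleave the benzyl ether and both peri 5-methoxy groups, and the route is rejoined at 18.

Further compounds
F1 | step 5 | 1-(4-bromophenyl)-3-(2-hydroxy-4,6-dimethoxyphenyl)propane-1,3-dione | COc1cc(O)c(C(=O)CC(=O)c2ccc(Br)cc2)c(OC)c1
F2 | step 9 | 2-(4-iodophenyl)-5,7-dimethoxy-4H-chromen-4-one | COc1cc(OC)c2c(=O)cc(-c3ccc(I)cc3)oc2c1
F3 | step 9 | [4-(5,7-dimethoxy-4-oxo-4H-chromen-2-yl)phenyl](2,4,6-trimethoxyphenyl)iodonium 4-methylbenzenesulfonate | COc1cc(OC)c2c(=O)cc(-c3ccc([I+]c4c(OC)cc(OC)cc4OC)cc3)oc2c1.Cc1ccc(S(=O)(=O)[O-])cc1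
F4 | step 8 | 7-(benzyloxy)-5-methoxy-2-(4-methoxyphenyl)-4H-chromen-4-one | COc1ccc(-c2cc(=O)c3c(OC)cc(OCc4ccccc4)cc3o2)cc1
F5 | step 8 | 7-(benzyloxy)-8-iodo-5-methoxy-2-(4-methoxyphenyl)-4H-chromen-4-one | COc1ccc(-c2cc(=O)c3c(OC)cc(OCc4ccccc4)c(I)c3o2)cc1
F6 | step 8 | 7-(benzyloxy)-5-methoxy-2-(4-methoxyphenyl)-8-(4,4,5,5-tetramethyl-1,3,2-dioxaborolan-2-yl)-4H-chromen-4-one | COc1ccc(-c2cc(=O)c3c(OC)cc(OCc4ccccc4)c(B4OC(C)(C)C(C)(C)O4)c3o2)cc1
F7 | step 8 | 7-(benzyloxy)-8-hydroxy-5-methoxy-2-(4-methoxyphenyl)-4H-chromen-4-one | COc1ccc(-c2cc(=O)c3c(OC)cc(OCc4ccccc4)c(O)c3o2)cc1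
F8 | step 8 | 7-(benzyloxy)-8-[4-(5,7-dimethoxy-4-oxo-4H-chromen-2-yl)phenoxy]-5-methoxy-2-(4-methoxyphenyl)-4H-chromen-4-one | COc1ccc(-c2cc(=O)c3c(OC)cc(OCc4ccccc4)c(Oc4ccc(-c5cc(=O)c6c(OC)cc(OC)cc6o5)cc4)c3o2)cc1
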